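**Conventions and assumption.** Flavone numbering is used: ring A = C5–C8, ring C = O1/C2/C3/C4, ring B = C1'–C6'. C9 is the methylene on C3, and C10 is the oxygenated carbon bonded through its oxygen to C2'. "Oxepino-flavone" means this C2–C3–C9–C10–O–C2'–C1' ring fused to the flavone. TES = triethylsilyl, Bn = benzyl, TBS = tert-butyldimethylsilyl. Assumption: C10 is R as drawn (O > C(CH3)2OH > C9 > H); which antipode of the hydrogenation ligand gives R is to be settled by screening both.

## The problem

The target is a 5,7,4'-trihydroxyflavone in which C3 of ring C and the 2'-oxygen of ring B are tied together by the two-carbon bridge C9H2–C10H, so that a seven-membered oxepine is fused across the C2–C1' bond. Ring A is a fully substituted phloroglucinol nucleus with prenyl groups at C6 and C8. The only stereocentre is C10 (R), which carries the aryl ether oxygen, C9 and a 2-hydroxypropan-2-yl group. Nothing else in the molecule is chiral, so its configuration must come from a reagent, a catalyst or a separation; once set it has no acidifying neighbour and should not epimerise. The fragile parts are the two prenyl alkenes (lost on hydrogenation, cyclised onto the flanking 5- and 7-hydroxyls by acid), the tertiary alcohol (ionisation), the oxidation-prone phloroglucinol ring with its O- versus C-alkylation ambiguity, and C2 of the pyranone toward hard nucleophiles. The oxepine is the difficult ring: closing it through the C10–O bond would mean an etherification at a secondary carbon next to a quaternary carbinol. The structure offers a better opening. C9 is allylic to C2=C3 and can carry a phosphonium ylide, and C10, with its aryl-oxygen and its carbon substituent, is one oxidation level below the carbonyl carbon of a 2'-O ester of 2-hydroxyisobutyric acid. C9=C10 is therefore the retron of an intramolecular ester Wittig reaction that closes the oxepine as a cyclic enol ether, and the C10–H bond can then be delivered enantioselectively by hydrogenation, which must happen before the prenyl groups exist.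

## Retrosynthesis

**22 ⇒ 20 (O–acyl and O–Si bonds).** Compound 20 has the full carbon skeleton, with the 5- and 7-hydroxyls as acetates, the 4'-hydroxyl as a hindered ester and the tertiary alcohol as a TES ether. All three esters fall to methanolysis and the silyl ether to brief acid, so the last step must only be mild enough not to close chromans from the prenylphenols.

**20 ⇒ 19 ⇒ 18 ⇒ 17 (C6–CH2 and C8–CH2).** The prenyl groups cannot be carried from a prenylated ring-A building block because steps 12 and 13 are hydrogenations. Direct C-prenylation of diphenol 17 would give O/C and mono/di mixtures. Iodination of the free phloroglucinol ring of 17 at its only two open positions (18), capping as diacetate 19 and a twofold Stille coupling fix the positions instead. Compound 17 is ten carbons and two alkenes simpler than 20. The forward sequence requires that only ring A is iodinated, which the 4'-ester ensures, and that the stannane couples through its primary carbon.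

**17 ⇒ 16 ⇒ 15 (O–Bn; then C9–H and C10–H).** After removal of the benzyl ethers, 16 is read as the hydrogenation product of the achiral cyclic enol ether 15. The neighbouring cuts at C10 (the C10–O bond, or C9–C10 by alkylation) would require a preformed stereocentre that is then carried through a hindered substitution. The enol ether removes the stereocentre from every earlier intermediate. The forward reaction must add hydrogen to the Si face of C10 and leave the tetrasubstituted C2=C3 bond and the benzyl ethers alone.

**15 ⇒ 14 (C9=C10).** The Wittig transform opens the oxepine to phosphonium salt 14, whose 2'-ester is the acceptor. Closing the ring by C–O bond formation (phenol onto an alkyne, or aryl etherification) would raise 6-exo/7-endo questions or need a hindered alkoxide. The Wittig cut puts the ylide on the one carbon that is naturally acidified (C9) and needs only an ester made by simple acylation. The forward reaction must find the 2'-ester and no other carbonyl, and must olefinate, not merely transfer the acyl group.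

**14 ⇒ 12 ⇒ 11 (C9–P, then C3–C9).** The phosphonium salt comes from allylic alcohol 12, and 12 from 3-iodoflavone 11 by coupling with a hydroxymethyl donor. Making C9 from a 3-methylflavone by radical bromination is excluded by the benzyl ethers and the electron-rich ring A. A Stille coupling at the vinylic iodide is neutral and tolerates both aryl esters.

**11 ⇒ 10 (O1–C2 and C3–I).** Electrophilic iodocyclisation of the 2-alkoxyaryl ynone 10 forms the pyranone and installs the C3 iodide in one step. There is no regiochemical question because the two ortho benzyloxy groups of 10 are equivalent. The classical diketone route would need strong base, which the aryl esters would not survive, and a separate C3 halogenation in the presence of a phloroglucinol ring.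

**10 ⇒ 9 ⇒ 5 + 8 (C(sp)–C1').** Ynone 10 is the oxidation product of propargylic alcohol 9, which a Sonogashira coupling divides into aryl bromide 5 and alkynol 8. Alkynol 8 is two steps from 1,3,5-tris(benzyloxy)benzene 6 through aldehyde 7. Bromide 5 is the bis-ester of 4-bromoresorcinol 4 with acid chloride 3, which is two steps from 2-hydroxyisobutyric acid 1 through silyl ester 2. Both hydroxyls of 4 receive the same ester: the ortho one becomes C10 and the para one is a base-labile protecting group, so the two oxygens need not be differentiated.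

## Roads not taken

**Alternative 1: prenyl groups last on the finished tetracycle.** The cut is the two aryl–CH2 bonds at C6 and C8. In the forward direction the 6,8-diiodide triacetate A1 is coupled twice with tributyl(prenyl)stannane to give the target triacetate A2, and deacetylation finishes the synthesis.
- Merits: the prenyl alkenes appear at the latest possible point and never meet hydrogenation, acid or strong base; their positions are fixed by iodination of the phloroglucinol ring; both arrive in one operation.
- Weak points: this road does not say how the oxepine or C10 is made. With the 4'-oxygen free at the iodination stage, ring B (a resorcinol monoether) can compete with ring A. Both iodides are flanked by two ortho substituents, and coupling through the γ-carbon of the stannane is possible.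
- Comparison: in the handling of the prenyl groups it is as good as can be, and the chosen plan uses the same tactic in steps 14–16. The chosen plan adds what this road leaves open: a construction of the oxepine and of C10, and a 4'-ester in place from the start so that ring B cannot be iodinated.

**Alternative 2: intramolecular nitrile oxide cycloaddition, isoxazole as masked flavone.** The cut is C2–C3 and O–C4. Aldoxime A3 already carries (R)-C10 as an ether on the 2'-oxygen and ends in a ring-A aryl alkyne. It is oxidised to the nitrile oxide, which adds across the tethered alkyne to give isoxazole A4, closing the oxepine and the isoxazole together. Reductive N–O cleavage, release of an ortho phenol and cyclisation with loss of ammonia would then give the chromone.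
- Merits: C10 is set before any ring is formed, by established chemistry; two rings form in one step; the tether enforces the regiochemistry.
- Weak points: the C10–O–aryl bond of A3 must be made by substitution at a secondary carbon beside a quaternary carbinol. The dipolarophile is an electron-rich alkyne with two ortho substituents, so nitrile oxide dimerisation can compete. After the key step the flavone still has to be unmasked before the same late diprenylation.
- Comparison: in stereochemical certainty this road is better, because the configuration is set beforehand by established chemistry and does not rest on a catalyst screen. The chosen plan sets against it an achiral, shorter assembly in which the flavone is complete when the oxepine closes and a C10–O bond made by acylation, with a separation-based fallback for C10.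

**Alternative 3: ring B and oxepine by intramolecular Diels–Alder benzannulation.** The cut is C1'–C2' and C5'–C6'. Precursor A5 is a 2-ethynylchromone whose C10 oxygen carries the bis(trimethylsilyl) dienol ether of an acetoacetate. The diene adds to the alkyne and the adduct loses trimethylsilanol to give A6, with ring B and the oxepine formed together.
- Merits: two rings and two C–C bonds in one step; the 2',4'-oxygenation is dictated by the diene; C10 is set early and its oxygen is attached by acylation.
- Weak points: A5 is long to make and its ketene acetal is moisture-sensitive. It must be generated with base and silyl chloride beside a chromone whose C2 is itself an acceptor for silyl ketene acetals. A benzene ring that is available as resorcinol is built from scratch.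
- Comparison: it forms more rings per step and secures the stereocentre early, and is better in both respects. The chosen plan sets against it a bought ring B, far fewer steps to the cyclisation precursor and more robust intermediates.

Key step: step 11

## Route

Step 1
Reactants: 1 2-hydroxy-2-methylpropanoic acid (2-hydroxyisobutyric acid)
Product: 2 triethylsilyl 2-methyl-2-(triethylsilyloxy)propanoate
Conditions: TESCl (2.4 equiv), imidazole (5 equiv), DMAP (cat.), DMF, 0 °C → rt
Reagents that add atoms: chlorotriethylsilane, CC[Si](CC)(CC)Cl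
Why: Standard O-silylation of the carboxyl and the tertiary hydroxyl; the silyl ester is the handle for the next step.

Step 2
Reactants: 2 triethylsilyl 2-methyl-2-(triethylsilyloxy)propanoate
Product: 3 2-methyl-2-(triethylsilyloxy)propanoyl chloride
Conditions: (COCl)2 (1.2 equiv), DMF (cat.), CH2Cl2, 0 °C → rt; volatiles removed, bulb-to-bulb distillation
Reagents that add atoms: oxalyl chloride, ClC(=O)C(=O)Cl
Why: Silyl esters are converted into acid chlorides by oxalyl chloride with catalytic DMF (Vilsmeier-type activation) without formation of HCl, so the tertiary TES ether should survive; the by-products are volatile and are removed so that no silyl chloride reaches the next step.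

Step 3
Reactants: 4 4-bromobenzene-1,3-diol (4-bromoresorcinol); 3 2-methyl-2-(triethylsilyloxy)propanoyl chloride (2.3 equiv)
Product: 5 4-bromo-1,3-phenylene bis[2-methyl-2-(triethylsilyloxy)propanoate]
Conditions: Et3N (3 equiv), DMAP (0.1 equiv), CH2Cl2, 0 °C → rt
Reagents that add atoms: none
Why: DMAP-catalysed O-acylation of both phenols; using one ester for both oxygens avoids any differentiation, the ortho ester being the later Wittig acceptor and the para ester a base-labile protecting group that also deactivates ring B.

Step 4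
Reactants: 6 1,3,5-tris(benzyloxy)benzene
Product: 7 2,4,6-tris(benzyloxy)benzaldehyde
Conditions: POCl3 (1.3 equiv), DMF, 0 °C → rt; then H2O, 0 °C
Reagents that add atoms: N,N-dimethylformamide, CN(C)C=O; water, O
Why: Vilsmeier–Haack formylation of a strongly activated, threefold symmetric phloroglucinol triether, so only one mono-aldehyde can form.

Step 5
Reactants: 7 2,4,6-tris(benzyloxy)benzaldehyde
Product: 8 rac-1-[2,4,6-tris(benzyloxy)phenyl]prop-2-yn-1-ol
Conditions: HC≡CMgBr (1.3 equiv), THF, 0 °C; sat. aq. NH4Cl
Reagents that add atoms: ethynylmagnesium bromide, C#C[Mg]Br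
Why: 1,2-Addition of an alkynyl Grignard reagent to an aromatic aldehyde; the carbinol centre is racemic and is erased by the oxidation in step 7.

Step 6
Reactants: 5 4-bromo-1,3-phenylene bis[2-methyl-2-(triethylsilyloxy)propanoate]; 8 rac-1-[2,4,6-tris(benzyloxy)phenyl]prop-2-yn-1-ol
Product: 9 rac-4-{3-hydroxy-3-[2,4,6-tris(benzyloxy)phenyl]prop-1-ynyl}-1,3-phenylene bis[2-methyl-2-(triethylsilyloxy)propanoate]
Conditions: Pd(PPh3)2Cl2 (5 mol%), CuI (10 mol%), Et3N, THF, 60 °C
Reagents that add atoms: none
Why: Sonogashira coupling of a terminal alkyne with an aryl bromide; the tertiary amine does not attack the hindered aryl esters, and the acylated ortho oxygen cannot add to the new alkyne.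

Step 7
Reactants: 9 rac-4-{3-hydroxy-3-[2,4,6-tris(benzyloxy)phenyl]prop-1-ynyl}-1,3-phenylene bis[2-methyl-2-(triethylsilyloxy)propanoate]
Product: 10 4-{3-oxo-3-[2,4,6-tris(benzyloxy)phenyl]prop-1-ynyl}-1,3-phenylene bis[2-methyl-2-(triethylsilyloxy)propanoate]
Conditions: MnO2 (20 equiv), CH2Cl2, rt
Reagents that add atoms: none
Why: MnO2 oxidation of a benzylic and propargylic alcohol to the ynone under neutral conditions that should spare silyl ethers, aryl esters and benzyl ethers.

Step 8
Reactants: 10 4-{3-oxo-3-[2,4,6-tris(benzyloxy)phenyl]prop-1-ynyl}-1,3-phenylene bis[2-methyl-2-(triethylsilyloxy)propanoate]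
Product: 11 4-[5,7-bis(benzyloxy)-3-iodo-4-oxo-4H-chromen-2-yl]-1,3-phenylene bis[2-methyl-2-(triethylsilyloxy)propanoate]
Conditions: ICl (1.2 equiv), CH2Cl2, −78 °C; aq. Na2S2O3
Reagents that add atoms: iodine monochloride, ClI
Why: Iodine monochloride-induced electrophilic cyclisation of a 2-alkoxyaryl ynone: the iodonium-activated alkyne is attacked 6-endo-dig at its β-carbon by an ortho ether oxygen, and chloride dealkylates the oxonium ion (here with loss of benzyl chloride). The two ortho benzyloxy groups are equivalent, so one regioisomer is expected and the C3 iodide is installed in the same step.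

Step 9
Reactants: 11 4-[5,7-bis(benzyloxy)-3-iodo-4-oxo-4H-chromen-2-yl]-1,3-phenylene bis[2-methyl-2-(triethylsilyloxy)propanoate]
Product: 12 4-[5,7-bis(benzyloxy)-3-(hydroxymethyl)-4-oxo-4H-chromen-2-yl]-1,3-phenylene bis[2-methyl-2-(triethylsilyloxy)propanoate]
Conditions: Bu3SnCH2OH (1.5 equiv), Pd(PPh3)4 (10 mol%), 1,4-dioxane, 90 °C
Reagents that add atoms: (tributylstannyl)methanol, CCCC[Sn](CO)(CCCC)CCCC
Why: Stille coupling in which the stannane transfers its hydroxymethyl group to the vinylic iodide under neutral conditions; α-iodoenones add readily to zerovalent palladium, and the hindered esters and silyl ethers are inert.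

Step 10
Reactants: 12 4-[5,7-bis(benzyloxy)-3-(hydroxymethyl)-4-oxo-4H-chromen-2-yl]-1,3-phenylene bis[2-methyl-2-(triethylsilyloxy)propanoate]
Product: 14 ({5,7-bis(benzyloxy)-2-[2,4-bis(2-methyl-2-(triethylsilyloxy)propanoyloxy)phenyl]-4-oxo-4H-chromen-3-yl}methyl)triphenylphosphonium bromide, via 3-(bromomethyl)flavone 13 (not isolated)
Conditions: CBr4 (1.3 equiv), PPh3 (1.4 equiv), CH2Cl2, 0 °C; then PPh3 (2 equiv), toluene, 60 °C; trituration with Et2O
Reagents that add atoms: carbon tetrabromide, BrC(Br)(Br)Br; triphenylphosphine, c1ccc(cc1)P(c1ccccc1)c1ccccc1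
Why: Appel bromination of the primary allylic alcohol followed in the same flask by SN2 quaternisation of triphenylphosphine by the reactive allylic bromide; the bromide is not isolated, and the hindered 2'-ester cannot migrate to C9 under these neutral conditions.

Step 11
Reactants: 14 ({5,7-bis(benzyloxy)-2-[2,4-bis(2-methyl-2-(triethylsilyloxy)propanoyloxy)phenyl]-4-oxo-4H-chromen-3-yl}methyl)triphenylphosphonium bromide
Product: 15 5,7-bis(benzyloxy)-10-[2-(triethylsilyloxy)propan-2-yl]-9,10-didehydro-oxepino-flavon-4'-yl 2-methyl-2-(triethylsilyloxy)propanoate (cyclic enol ether with the double bond between C9 and C10)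
Conditions: KN(SiMe3)2 (1.05 equiv), THF, −78 °C; then toluene (0.005 M), −78 → 80 °C
Reagents that add atoms: none
Why: KN(SiMe3)2 removes a C9 proton of 14 to give the semi-stabilised allylic ylide, which adds to the carbonyl carbon of the neighbouring 2'-O ester in an intramolecular Wittig reaction; the oxaphosphetane collapses with loss of triphenylphosphine oxide, so the former ester carbon becomes the enol-ether carbon C10. The closest known reaction type is the intramolecular Wittig olefination of aryl esters by tethered benzylic phosphonium ylides that gives benzofurans and benzo-fused cyclic enol ethers. The oxepine (C2, C3, C9, C10, O, C2', C1') closes by 7-exo-trig attack of C9 on C10, the carbonyl oxygen being exocyclic to the forming ring. No stereocentre is created and the alkene geometry is fixed by the ring. The step needs site selectivity among three carbonyl groups and olefination in preference to acyl transfer: only the 2'-ester is within reach of C9, the hindered 4'-ester can react only between molecules and is held back by high dilution, and attack on C4 would give a three-membered ring. A non-nucleophilic amide base in an aprotic medium avoids ester cleavage, and if the adduct expels the 2'-phenoxide, that phenoxide stays tethered and can re-add, whereas loss of triphenylphosphine oxide is irreversible.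

Step 12
Reactants: 15 5,7-bis(benzyloxy)-10-[2-(triethylsilyloxy)propan-2-yl]-9,10-didehydro-oxepino-flavon-4'-yl 2-methyl-2-(triethylsilyloxy)propanoate
Product: 16 (10R)-5,7-bis(benzyloxy)-10-[2-(triethylsilyloxy)propan-2-yl]-9,10-dihydro-oxepino-flavon-4'-yl 2-methyl-2-(triethylsilyloxy)propanoate
Conditions: H2 (50 bar), [Ir(cod)((S)-tBu-PHOX)][B(3,5-(CF3)2C6H3)4] or its mirror image (2 mol%), CH2Cl2, 25 °C
Reagents that add atoms: none
Why: Iridium N,P-ligand-catalysed asymmetric hydrogenation of a trisubstituted aryl enol ether, the reaction type used for 2-substituted 4H-chromenes. (R)-C10 arises by catalyst-controlled delivery of hydrogen to the Si face of C10, the ligand antipode being chosen accordingly. The tetrasubstituted, vinylogous-ester C2=C3 bond and the benzyl ethers are not expected to react.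

Step 13
Reactants: 16 (10R)-5,7-bis(benzyloxy)-10-[2-(triethylsilyloxy)propan-2-yl]-9,10-dihydro-oxepino-flavon-4'-yl 2-methyl-2-(triethylsilyloxy)propanoate
Product: 17 (10R)-5,7-dihydroxy-10-[2-(triethylsilyloxy)propan-2-yl]-9,10-dihydro-oxepino-flavon-4'-yl 2-methyl-2-(triethylsilyloxy)propanoate
Conditions: H2 (1 atm), 10% Pd/C, EtOAc, rt
Reagents that add atoms: none
Why: Hydrogenolysis of aryl benzyl ethers over Pd/C; ethyl acetate is used in place of methanol so that the TES ether is not solvolysed, and the C10–O bond is a non-benzylic alkyl aryl ether, so the stereocentre is not at risk.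

Step 14
Reactants: 17 (10R)-5,7-dihydroxy-10-[2-(triethylsilyloxy)propan-2-yl]-9,10-dihydro-oxepino-flavon-4'-yl 2-methyl-2-(triethylsilyloxy)propanoate
Product: 18 (10R)-5,7-dihydroxy-6,8-diiodo-10-[2-(triethylsilyloxy)propan-2-yl]-9,10-dihydro-oxepino-flavon-4'-yl 2-methyl-2-(triethylsilyloxy)propanoate
Conditions: N-iodosuccinimide (2.1 equiv), DMF, 0 °C → rt, dark
Reagents that add atoms: N-iodosuccinimide, O=C1CCC(=O)N1I
Why: Electrophilic aromatic iodination of the free 5,7-dihydroxy ring A at its only open positions C6 and C8; ring B has no free phenol and its 4'-oxygen is an ester, so it should not react under these neutral conditions.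

Step 15
Reactants: 18 (10R)-5,7-dihydroxy-6,8-diiodo-10-[2-(triethylsilyloxy)propan-2-yl]-9,10-dihydro-oxepino-flavon-4'-yl 2-methyl-2-(triethylsilyloxy)propanoate
Product: 19 (10R)-5,7-diacetoxy-6,8-diiodo-10-[2-(triethylsilyloxy)propan-2-yl]-9,10-dihydro-oxepino-flavon-4'-yl 2-methyl-2-(triethylsilyloxy)propanoate
Conditions: Ac2O, pyridine, DMAP (cat.), rt
Reagents that add atoms: acetic anhydride, CC(=O)OC(C)=O
Why: DMAP-catalysed acetylation of both phenols, the chelated 5-hydroxyl included, so that acidic phenols do not protonate the allylic stannane or bind the catalyst in the coupling.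

Step 16
Reactants: 19 (10R)-5,7-diacetoxy-6,8-diiodo-10-[2-(triethylsilyloxy)propan-2-yl]-9,10-dihydro-oxepino-flavon-4'-yl 2-methyl-2-(triethylsilyloxy)propanoate
Product: 20 (10R)-5,7-diacetoxy-6,8-bis(3-methylbut-2-enyl)-10-[2-(triethylsilyloxy)propan-2-yl]-9,10-dihydro-oxepino-flavon-4'-yl 2-methyl-2-(triethylsilyloxy)propanoate
Conditions: tributyl(3-methylbut-2-enyl)stannane (3 equiv), Pd(PPh3)4 (10 mol%), DMF, 90 °C
Reagents that add atoms: tributyl(3-methylbut-2-enyl)stannane, CCCC[Sn](CC=C(C)C)(CCCC)CCCC
Why: Twofold Stille coupling of the aryl iodides with the prenylstannane; reductive elimination from the less hindered terminus of the allyl-palladium intermediate gives the linear 3-methylbut-2-enyl groups, and the alkenes enter only after both hydrogenations.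

Step 17
Reactants: 20 (10R)-5,7-diacetoxy-6,8-bis(3-methylbut-2-enyl)-10-[2-(triethylsilyloxy)propan-2-yl]-9,10-dihydro-oxepino-flavon-4'-yl 2-methyl-2-(triethylsilyloxy)propanoate
Product: 22 CNP0328977.2 [(10R)-5,7,4'-trihydroxy-10-(2-hydroxypropan-2-yl)-6,8-bis(3-methylbut-2-enyl)-9,10-dihydro-oxepino-flavone], via tertiary-O-TES triol 21 (not isolated)
Conditions: K2CO3 (6 equiv), MeOH, 35 °C, argon; then 2 M aq. HCl to pH 1, rt
Reagents that add atoms: none
Why: Base-catalysed methanolysis (Zemplén-type transesterification) removes the three aryl esters, and brief acidification cleaves the tertiary TES ether; the conditions should be too mild to cyclise the prenyl groups onto the neighbouring phenols or ionise the tertiary alcohol, and C10 is not touched.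

## Compound list

1 | 2-hydroxy-2-methylpropanoic acid | CC(C)(O)C(=O)O | starting material
2 | triethylsilyl 2-methyl-2-(triethylsilyloxy)propanoate | CC[Si](CC)(CC)OC(C)(C)C(=O)O[Si](CC)(CC)CC | intermediate
3 | 2-methyl-2-(triethylsilyloxy)propanoyl chloride | CC[Si](CC)(CC)OC(C)(C)C(=O)Cl | intermediate
4 | 4-bromobenzene-1,3-diol | Oc1ccc(Br)c(O)c1 | starting material
5 | 4-bromo-1,3-phenylene bis[2-methyl-2-(triethylsilyloxy)propanoate] | CC[Si](CC)(CC)OC(C)(C)C(=O)Oc1ccc(Br)c(OC(=O)C(C)(C)O[Si](CC)(CC)CC)c1 | intermediate
6 | 1,3,5-tris(benzyloxy)benzene | c1ccc(COc2cc(OCc3ccccc3)cc(OCc3ccccc3)c2)cc1 | starting material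
7 | 2,4,6-tris(benzyloxy)benzaldehyde | O=Cc1c(OCc2ccccc2)cc(OCc2ccccc2)cc1OCc1ccccc1 | intermediate
8 | rac-1-[2,4,6-tris(benzyloxy)phenyl]prop-2-yn-1-ol | C#CC(O)c1c(OCc2ccccc2)cc(OCc2ccccc2)cc1OCc1ccccc1 | intermediate
9 | rac-4-{3-hydroxy-3-[2,4,6-tris(benzyloxy)phenyl]prop-1-ynyl}-1,3-phenylene bis[2-methyl-2-(triethylsilyloxy)propanoate] | CC[Si](CC)(CC)OC(C)(C)C(=O)Oc1ccc(C#CC(O)c2c(OCc3ccccc3)cc(OCc3ccccc3)cc2OCc2ccccc2)c(OC(=O)C(C)(C)O[Si](CC)(CC)CC)c1 | intermediate
10 | 4-{3-oxo-3-[2,4,6-tris(benzyloxy)phenyl]prop-1-ynyl}-1,3-phenylene bis[2-methyl-2-(triethylsilyloxy)propanoate] | CC[Si](CC)(CC)OC(C)(C)C(=O)Oc1ccc(C#CC(=O)c2c(OCc3ccccc3)cc(OCc3ccccc3)cc2OCc2ccccc2)c(OC(=O)C(C)(C)O[Si](CC)(CC)CC)c1 | intermediate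
11 | 4-[5,7-bis(benzyloxy)-3-iodo-4-oxo-4H-chromen-2-yl]-1,3-phenylene bis[2-methyl-2-(triethylsilyloxy)propanoate] | O=c1c(I)c(-c2ccc(OC(=O)C(C)(C)O[Si](CC)(CC)CC)cc2OC(=O)C(C)(C)O[Si](CC)(CC)CC)oc2cc(OCc3ccccc3)cc(OCc3ccccc3)c12 | intermediate
12 | 4-[5,7-bis(benzyloxy)-3-(hydroxymethyl)-4-oxo-4H-chromen-2-yl]-1,3-phenylene bis[2-methyl-2-(triethylsilyloxy)propanoate] | O=c1c(CO)c(-c2ccc(OC(=O)C(C)(C)O[Si](CC)(CC)CC)cc2OC(=O)C(C)(C)O[Si](CC)(CC)CC)oc2cc(OCc3ccccc3)cc(OCc3ccccc3)c12 | intermediate
13 | 4-[5,7-bis(benzyloxy)-3-(bromomethyl)-4-oxo-4H-chromen-2-yl]-1,3-phenylene bis[2-methyl-2-(triethylsilyloxy)propanoate] | O=c1c(CBr)c(-c2ccc(OC(=O)C(C)(C)O[Si](CC)(CC)CC)cc2OC(=O)C(C)(C)O[Si](CC)(CC)CC)oc2cc(OCc3ccccc3)cc(OCc3ccccc3)c12 | intermediate (not isolated)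
14 | ({5,7-bis(benzyloxy)-2-[2,4-bis(2-methyl-2-(triethylsilyloxy)propanoyloxy)phenyl]-4-oxo-4H-chromen-3-yl}methyl)triphenylphosphonium bromide | [Br-].O=c1c(C[P+](c2ccccc2)(c2ccccc2)c2ccccc2)c(-c2ccc(OC(=O)C(C)(C)O[Si](CC)(CC)CC)cc2OC(=O)C(C)(C)O[Si](CC)(CC)CC)oc2cc(OCc3ccccc3)cc(OCc3ccccc3)c12 | intermediate
15 | 5,7-bis(benzyloxy)-10-[2-(triethylsilyloxy)propan-2-yl]-9,10-didehydro-oxepino-flavon-4'-yl 2-methyl-2-(triethylsilyloxy)propanoate | O=c1c2c(OCc3ccccc3)cc(OCc3ccccc3)cc2oc2c1C=C(C(C)(C)O[Si](CC)(CC)CC)Oc1cc(OC(=O)C(C)(C)O[Si](CC)(CC)CC)ccc1-2 | intermediate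
16 | (10R)-5,7-bis(benzyloxy)-10-[2-(triethylsilyloxy)propan-2-yl]-9,10-dihydro-oxepino-flavon-4'-yl 2-methyl-2-(triethylsilyloxy)propanoate | O=c1c2c(OCc3ccccc3)cc(OCc3ccccc3)cc2oc2c1C[C@H](C(C)(C)O[Si](CC)(CC)CC)Oc1cc(OC(=O)C(C)(C)O[Si](CC)(CC)CC)ccc1-2 | intermediate
17 | (10R)-5,7-dihydroxy-10-[2-(triethylsilyloxy)propan-2-yl]-9,10-dihydro-oxepino-flavon-4'-yl 2-methyl-2-(triethylsilyloxy)propanoate | O=c1c2c(O)cc(O)cc2oc2c1C[C@H](C(C)(C)O[Si](CC)(CC)CC)Oc1cc(OC(=O)C(C)(C)O[Si](CC)(CC)CC)ccc1-2 | intermediate
18 | (10R)-5,7-dihydroxy-6,8-diiodo-10-[2-(triethylsilyloxy)propan-2-yl]-9,10-dihydro-oxepino-flavon-4'-yl 2-methyl-2-(triethylsilyloxy)propanoate | O=c1c2c(O)c(I)c(O)c(I)c2oc2c1C[C@H](C(C)(C)O[Si](CC)(CC)CC)Oc1cc(OC(=O)C(C)(C)O[Si](CC)(CC)CC)ccc1-2 | intermediate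
19 | (10R)-5,7-diacetoxy-6,8-diiodo-10-[2-(triethylsilyloxy)propan-2-yl]-9,10-dihydro-oxepino-flavon-4'-yl 2-methyl-2-(triethylsilyloxy)propanoate | O=c1c2c(OC(C)=O)c(I)c(OC(C)=O)c(I)c2oc2c1C[C@H](C(C)(C)O[Si](CC)(CC)CC)Oc1cc(OC(=O)C(C)(C)O[Si](CC)(CC)CC)ccc1-2 | intermediate
20 | (10R)-5,7-diacetoxy-6,8-bis(3-methylbut-2-enyl)-10-[2-(triethylsilyloxy)propan-2-yl]-9,10-dihydro-oxepino-flavon-4'-yl 2-methyl-2-(triethylsilyloxy)propanoate | O=c1c2c(OC(C)=O)c(CC=C(C)C)c(OC(C)=O)c(CC=C(C)C)c2oc2c1C[C@H](C(C)(C)O[Si](CC)(CC)CC)Oc1cc(OC(=O)C(C)(C)O[Si](CC)(CC)CC)ccc1-2 | intermediate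
21 | (10R)-5,7,4'-trihydroxy-6,8-bis(3-methylbut-2-enyl)-10-[2-(triethylsilyloxy)propan-2-yl]-9,10-dihydro-oxepino-flavone | O=c1c2c(O)c(CC=C(C)C)c(O)c(CC=C(C)C)c2oc2c1C[C@H](C(C)(C)O[Si](CC)(CC)CC)Oc1cc(O)ccc1-2 | intermediate (not isolated)
22 | CNP0328977.2, (10R)-5,7,4'-trihydroxy-10-(2-hydroxypropan-2-yl)-6,8-bis(3-methylbut-2-enyl)-9,10-dihydro-oxepino-flavone | CC(C)=CCc1c(O)c(CC=C(C)C)c2oc3c(c(=O)c2c1O)C[C@H](C(C)(C)O)Oc1cc(O)ccc1-3 | target

## Step count and least certain steps

Total: 17 steps. Longest linear sequence: 15 steps (steps 1–3, then 6–17); the ring-A branch (steps 4 and 5) joins at step 6.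

**Step 11 (key step).** The oxaphosphetane is crowded, with a triphenylphosphonio group on C9 and a quaternary silyloxy carbon on C10, so the seven-membered closure may be slow. The ylide may then merely be acylated, with expulsion of the 2'-phenoxide, or may react between molecules. A first adjustment within the step is a tributylphosphonium salt in place of the triphenyl one. The fallback sets out from 12 and forms the same bond by reductive carbonyl coupling. Oxidation of 12 with MnO2 in CH2Cl2 should give the 3-formylflavone, 4-[5,7-bis(benzyloxy)-3-formyl-4-oxo-4H-chromen-2-yl]-1,3-phenylene bis[2-methyl-2-(triethylsilyloxy)propanoate] F1. A titanium-induced intramolecular oxo-ester coupling of the McMurry type (TiCl3, Zn dust, DME, reflux, slow addition) would then join the aldehyde carbon C9 to the 2'-ester carbon C10 with loss of both oxygens. This comes back to the route at 15.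

**Step 12.** The enol ether is trisubstituted and flanked by a quaternary carbon, so hydrogenation may be slow or poorly face-selective, and the acidic iridium hydride may cleave the enol ether. The fallback sets out from 15 and replaces catalyst control by separation. Hydrogenation over Pd/C (H2, 5 bar, EtOAc) should saturate C9=C10 and remove both benzyl groups in one operation to give racemic 17 F2. Preparative chromatography on a chiral stationary phase would give the (10R)-enantiomer, which is 17, where the route is rejoined. Half of the material is lost and one step is saved.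

**Step 8.** The iodonium ion may be captured by the carbonyl oxygen of the ortho ester of ring B in place of the ring-A ether oxygen, the electron-rich ring A may be iodinated, or silyl groups may be lost. The fallback postpones the acylation until after the cyclisation. It sets out from 4 and 8 and returns at 11.
- Silylation of 4 (TBSCl, imidazole, DMF) gives 4-bromo-1,3-bis(tert-butyldimethylsilyloxy)benzene F3.
- Sonogashira coupling of F3 with 8 (Pd(PhCN)2Cl2, P(t-Bu)3, CuI, i-Pr2NH, dioxane) gives rac-3-[2,4-bis(tert-butyldimethylsilyloxy)phenyl]-1-[2,4,6-tris(benzyloxy)phenyl]prop-2-yn-1-ol F4.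
- MnO2 oxidation gives 3-[2,4-bis(tert-butyldimethylsilyloxy)phenyl]-1-[2,4,6-tris(benzyloxy)phenyl]prop-2-yn-1-one F5.
- ICl at −78 °C gives 5,7-bis(benzyloxy)-2-[2,4-bis(tert-butyldimethylsilyloxy)phenyl]-3-iodo-4H-chromen-4-one F6.
- HF·pyridine in THF gives 5,7-bis(benzyloxy)-2-(2,4-dihydroxyphenyl)-3-iodo-4H-chromen-4-one F7.
- Acylation of F7 with 3 (Et3N, DMAP) as in step 3 gives 11.

**Step 16.** Both iodides are flanked by two ortho substituents, so the second coupling may stall and protodeiodination may intervene; the stannane may also couple through its γ-carbon and deliver 1,1-dimethylallyl groups. The fallback sets out from 19 and separates C–C bond formation from the installation of the trisubstituted alkene. A twofold Stille coupling with allyltributylstannane (Pd(PPh3)4, DMF, 80 °C) should give the 6,8-diallyl compound, (10R)-5,7-diacetoxy-6,8-diallyl-10-[2-(triethylsilyloxy)propan-2-yl]-9,10-dihydro-oxepino-flavon-4'-yl 2-methyl-2-(triethylsilyloxy)propanoate F8. Cross-metathesis of both allyl groups with 2-methyl-2-butene (second-generation Grubbs catalyst, CH2Cl2, 40 °C) would convert F8 into 20, where the route is rejoined.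

## Further compounds

F1 | step 11 | 4-[5,7-bis(benzyloxy)-3-formyl-4-oxo-4H-chromen-2-yl]-1,3-phenylene bis[2-methyl-2-(triethylsilyloxy)propanoate] | O=Cc1c(-c2ccc(OC(=O)C(C)(C)O[Si](CC)(CC)CC)cc2OC(=O)C(C)(C)O[Si](CC)(CC)CC)oc2cc(OCc3ccccc3)cc(OCc3ccccc3)c2c1=O
F2 | step 12 | racemic 17, rac-5,7-dihydroxy-10-[2-(triethylsilyloxy)propan-2-yl]-9,10-dihydro-oxepino-flavon-4'-yl 2-methyl-2-(triethylsilyloxy)propanoate | O=c1c2c(O)cc(O)cc2oc2c1CC(C(C)(C)O[Si](CC)(CC)CC)Oc1cc(OC(=O)C(C)(C)O[Si](CC)(CC)CC)ccc1-2
F3 | step 8 | 4-bromo-1,3-bis(tert-butyldimethylsilyloxy)benzene | CC(C)(C)[Si](C)(C)Oc1ccc(Br)c(O[Si](C)(C)C(C)(C)C)c1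
F4 | step 8 | rac-3-[2,4-bis(tert-butyldimethylsilyloxy)phenyl]-1-[2,4,6-tris(benzyloxy)phenyl]prop-2-yn-1-ol | CC(C)(C)[Si](C)(C)Oc1ccc(C#CC(O)c2c(OCc3ccccc3)cc(OCc3ccccc3)cc2OCc2ccccc2)c(O[Si](C)(C)C(C)(C)C)c1
F5 | step 8 | 3-[2,4-bis(tert-butyldimethylsilyloxy)phenyl]-1-[2,4,6-tris(benzyloxy)phenyl]prop-2-yn-1-one | CC(C)(C)[Si](C)(C)Oc1ccc(C#CC(=O)c2c(OCc3ccccc3)cc(OCc3ccccc3)cc2OCc2ccccc2)c(O[Si](C)(C)C(C)(C)C)c1
F6 | step 8 | 5,7-bis(benzyloxy)-2-[2,4-bis(tert-butyldimethylsilyloxy)phenyl]-3-iodo-4H-chromen-4-one | O=c1c(I)c(-c2ccc(O[Si](C)(C)C(C)(C)C)cc2O[Si](C)(C)C(C)(C)C)oc2cc(OCc3ccccc3)cc(OCc3ccccc3)c12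
F7 | step 8 | 5,7-bis(benzyloxy)-2-(2,4-dihydroxyphenyl)-3-iodo-4H-chromen-4-one | O=c1c(I)c(-c2ccc(O)cc2O)oc2cc(OCc3ccccc3)cc(OCc3ccccc3)c12
F8 | step 16 | (10R)-5,7-diacetoxy-6,8-diallyl-10-[2-(triethylsilyloxy)propan-2-yl]-9,10-dihydro-oxepino-flavon-4'-yl 2-methyl-2-(triethylsilyloxy)propanoate | O=c1c2c(OC(C)=O)c(CC=C)c(OC(C)=O)c(CC=C)c2oc2c1C[C@H](C(C)(C)O[Si](CC)(CC)CC)Oc1cc(OC(=O)C(C)(C)O[Si](CC)(CC)CC)ccc1-2
A1 | alternative 1 | (10R)-6,8-diiodo oxepino-flavone core as its 5,7,4'-triacetate | CC(=O)Oc1c(I)c(OC(C)=O)c(I)c2oc3c(c(=O)c12)C[C@H](C(C)(C)O)Oc1cc(OC(C)=O)ccc1-3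
A2 | alternative 1 | target as its 5,7,4'-triacetate | CC(=O)Oc1c(CC=C(C)C)c(OC(C)=O)c(CC=C(C)C)c2oc3c(c(=O)c12)C[C@H](C(C)(C)O)Oc1cc(OC(C)=O)ccc1-3
A3 | alternative 2 | (R)-2-{[2-hydroxy-2-methyl-6-(2,4,6-tris(benzyloxy)phenyl)hex-5-yn-3-yl]oxy}-4-(triisopropylsilyloxy)benzaldehyde oxime | CC(C)(O)[C@@H](CC#Cc1c(OCc2ccccc2)cc(OCc2ccccc2)cc1OCc1ccccc1)Oc1cc(O[Si](C(C)C)(C(C)C)C(C)C)ccc1C=NO
A4 | alternative 2 | (R)-oxepine-fused 5-[2,4,6-tris(benzyloxy)phenyl]isoxazole (tricyclic benzoxepino-isoxazole), ring-B oxygen as triisopropylsilyl ether | CC(C)(O)[C@H]1Cc2c(-c3c(OCc4ccccc4)cc(OCc4ccccc4)cc3OCc3ccccc3)onc2-c2ccc(O[Si](C(C)C)(C(C)C)C(C)C)cc2O1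
A5 | alternative 3 | (R)-5,7-bis(benzyloxy)-2-ethynyl-3-{2-[1,3-bis(trimethylsilyloxy)buta-1,3-dienyloxy]-3-methyl-3-(trimethylsilyloxy)butyl}-4H-chromen-4-one | O=c1c2c(OCc3ccccc3)cc(OCc3ccccc3)cc2oc(C#C)c1C[C@H](C(C)(C)O[Si](C)(C)C)OC(O[Si](C)(C)C)=CC(=C)O[Si](C)(C)C
A6 | alternative 3 | (R)-5,7-di-O-benzyl oxepino-flavone core with 4'-O-trimethylsilyl and tertiary O-trimethylsilyl groups | O=c1c2c(OCc3ccccc3)cc(OCc3ccccc3)cc2oc2c1C[C@H](C(C)(C)O[Si](C)(C)C)Oc1cc(O[Si](C)(C)C)ccc1-2
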